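**Plan**

1. Rings are lettered A (2,4,6-trihydroxyphenoxy end) to H (3,4,5-trihydroxyphenoxy end) and all 21 hydroxyls travel as methyl ethers. The retrosynthesis cuts, in this order, the 21 O–CH3 bonds, the E–O–F ether at the ring F carbon, the F–O–G ether at the ring F carbon, and then rings E and G themselves.
2. Enabling feature: rings G and E are benzenes with five contiguous oxygens and one C–H (ring G: C-1 O to ring F, C-2 O to ring H, C-3/C-4/C-5 OH, C-6 H). Cutting C-1–C-6 unravels such a ring to a 4-methoxy-4-(1-methoxyvinyl)cyclobutenone, in which C-1 to C-4 are the four carbons of squaric acid and C-5/C-6 are the vinyl ether. The flanked aryloxy group (ring H on G, ring D on E) is installed by addition–elimination on a squaric ester chloride, which also solves the D–O–E ether with its four ortho substituents.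
3. The A–D part is cut at its three ethers into 2,4,6-trimethoxyphenol and two bromobenzaldehydes (one used twice); each formyl group is a latent phenol (Ullmann coupling, then Dakin oxidation).
4. Forward: squaric acid → ester chloride → ring G built onto the ring H phenol (H–G phenol) → ring F joined at its iodide (H–G–F bromide). In parallel A → A–B → A–B–C → A–D phenol, then ring E built onto it by the same ring expansion. Finally A–E phenol + H–G–F bromide, then global demethylation.
5. Stereochemistry: the target has no stereocentre; the only one on the way (the racemic C-4 of the two cyclobutenones) becomes sp2 in the ring expansion.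

Key step: step 6

Remarks on the chemistry:
- The diaryl ether axes are taken as freely rotating, so only constitution and regiochemistry need control.
- ArAD below means the aryl group of the A–D phenol made in step 16, 4-{6-[2,6-dimethoxy-4-(2,4,6-trimethoxyphenoxy)phenoxy]-2,3,4-trimethoxyphenoxy}-2,6-dimethoxyphenyl.
- The ester chloride of step 2 is made in one batch that serves steps 3 and 17.
- The organolithium reagent of step 4 is made fresh by that procedure on the day of each addition (steps 5 and 18).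

**Route**

Step 1
Reactants: 1 squaric acid (3,4-dihydroxycyclobut-3-ene-1,2-dione)
Product: 2 squaryl dichloride (3,4-dichlorocyclobut-3-ene-1,2-dione)
Conditions: (COCl)2 (2.2 equiv), DMF (cat.), CH2Cl2, rt → 40 °C; sublimation
Reagents that add atoms: oxalyl chloride, O=C(Cl)C(Cl)=O
Why: Acid chloride formation on the vinylogous acid by the Vilsmeier reagent generated from oxalyl chloride and DMF, driven by loss of CO, CO2 and HCl.

Step 2
Reactants: 2 squaryl dichloride
Product: 3 3-chloro-4-methoxycyclobut-3-ene-1,2-dione (squaric acid methyl ester chloride)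
Conditions: MeOH (1.0 equiv, slow addition), Et2O, −30 °C → rt, Ar sweep; short-path distillation; stored under Ar at −20 °C
Reagents that add atoms: methanol, CO
Why: Addition–elimination (vinylogous acyl substitution) of one chloride by methanol; the new methoxy oxygen donates into the ring double bond and lowers the electrophilicity of the remaining chloride-bearing carbon, so one equivalent of alcohol at low temperature should stop at the ester chloride.

Step 3
Reactants: 3 3-chloro-4-methoxycyclobut-3-ene-1,2-dione; 4 3,4,5-trimethoxyphenol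
Product: 5 3-methoxy-4-(3,4,5-trimethoxyphenoxy)cyclobut-3-ene-1,2-dione
Conditions: 4 (1.0 equiv), i-Pr2NEt (1.1 equiv), THF, −78 °C → rt
Reagents that add atoms: none
Why: Addition–elimination (vinylogous acyl substitution) in which the phenoxide of 4 attacks the chloride-bearing carbon and expels chloride, the only good leaving group, so the bond from the ring H oxygen to the future C-2 of ring G is made without aryl coupling.

Step 4
Reactants: 6 methyl vinyl ether
Product: 7 1-methoxyvinyllithium (THF solution)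
Conditions: 6 (1.5 equiv), t-BuLi (1.0 equiv, pentane), THF, −78 → 0 °C, Ar; titrated, re-cooled to −78 °C and used the same day
Reagents that add atoms: tert-butyllithium, [Li]C(C)(C)C
Why: α-Metalation of the enol ether at its oxygen-bearing sp2 carbon, whose C–H bond is acidified by the oxygen that also coordinates lithium; the excess of volatile 6 ensures that no t-BuLi is left to attack the squarates in steps 5 and 18.

Step 5
Reactants: 5 3-methoxy-4-(3,4,5-trimethoxyphenoxy)cyclobut-3-ene-1,2-dione; 7 1-methoxyvinyllithium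
Product: 9 3,4-dimethoxy-4-(1-methoxyethenyl)-2-(3,4,5-trimethoxyphenoxy)cyclobut-2-en-1-one (racemic), via lithium alkoxide 8 (not isolated)
Conditions: 7 (1.2 equiv) added to 5, THF, −78 °C; then MeOTf (1.5 equiv), −78 → 0 °C
Reagents that add atoms: methyl triflate, COS(=O)(=O)C(F)(F)F
Why: 1,2-Addition of an α-lithiated enol ether to a squarate carbonyl followed by O-methylation of the lithium alkoxide in the flask: the carbonyl conjugated through the ring double bond with the aryloxy group (a weaker donor than methoxy, and the carbonyl farther from the aryl group) is the more electrophilic one and should be attacked, which places the aryloxy group α to the surviving carbonyl; the new quaternary carbon forms as a racemate that step 6 erases, and trapping in the flask avoids base-induced rearrangement of a free 4-hydroxycyclobutenone.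

Step 6
Reactants: 9 3,4-dimethoxy-4-(1-methoxyethenyl)-2-(3,4,5-trimethoxyphenoxy)cyclobut-2-en-1-one
Product: 12 3,4,5-trimethoxy-2-(3,4,5-trimethoxyphenoxy)phenol (H–G phenol), via dienylketene 10 (not isolated), via cyclohexadienone 11 (not isolated)
Conditions: PhMe (degassed), 110 °C, Ar
Reagents that add atoms: none
Why: Heating opens the cyclobutenone by a four-electron conrotatory electrocyclic cleavage of the C-1–C-4 bond to dienylketene 10, whose ketene carbon and vinyl terminus join in a six-electron disrotatory electrocyclisation to cyclohexa-2,4-dienone 11, and enolisation gives phenol 12 (Moore–Liebeskind ring expansion of 4-alkenyl-4-alkoxycyclobutenones). Ring G is thus closed by a 6π electrocyclisation that forms only the C-1–C-6 bond, four ring carbons coming from the squarate and two from the methoxyvinyl group, with all five oxygens already in place. No stereocentre is created, and the racemic quaternary carbon of 9 becomes an aromatic carbon. The step needs the vinyl group, not the geminal methoxy group, to rotate inward on ring opening so that the central double bond of 10 is Z; the strong preference of the oxygen donor at C-4 for outward rotation (torquoselectivity) secures this. The free hydroxyl ends up next to the lone C–H and the ring H aryloxy group between OH and OMe as a direct consequence of the regiochemistry fixed in step 5, and exclusion of air protects the electron-rich phenol.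

Step 7
Reactants: 13 4-bromo-2-methoxyphenol
Product: 14 4-bromo-2-iodo-6-methoxyphenol
Conditions: NIS, TsOH·H2O (10 mol %), MeCN, rt
Reagents that add atoms: N-iodosuccinimide, O=C1CCC(=O)N1I
Why: Electrophilic aromatic iodination directed by the free hydroxyl to its only open ortho position, the para position being blocked by bromine.

Step 8
Reactants: 14 4-bromo-2-iodo-6-methoxyphenol
Product: 15 5-bromo-1-iodo-2,3-dimethoxybenzene
Conditions: MeI, K2CO3, acetone, reflux
Reagents that add atoms: iodomethane, CI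
Why: Williamson O-methylation of the phenoxide, giving the ring F building block with two halides of different reactivity.

Step 9
Reactants: 12 3,4,5-trimethoxy-2-(3,4,5-trimethoxyphenoxy)phenol; 15 5-bromo-1-iodo-2,3-dimethoxybenzene
Product: 16 5-bromo-2,3-dimethoxy-1-[3,4,5-trimethoxy-2-(3,4,5-trimethoxyphenoxy)phenoxy]benzene (H–G–F bromide)
Conditions: CuI (10 mol %), picolinic acid (20 mol %), K3PO4, DMSO, 70 °C, Ar; 15 (1.5 equiv)
Reagents that add atoms: none
Why: Ullmann-type diaryl ether coupling in which monovalent copper inserts into the C–I bond much faster than into the C–Br bond, so with excess 15 at moderate temperature only the iodide position (C-5 of ring F) is etherified and the bromide is kept for step 20.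

Step 10
Reactants: 17 2,4,6-trimethoxyphenol; 18 4-bromo-2,6-dimethoxybenzaldehyde
Product: 19 2,6-dimethoxy-4-(2,4,6-trimethoxyphenoxy)benzaldehyde (A–B aldehyde)
Conditions: CuI (10 mol %), picolinic acid (20 mol %), K3PO4, DMSO, 90 °C, Ar
Reagents that add atoms: none
Why: Ullmann diaryl ether coupling of a di-ortho-substituted phenol, for which the CuI/picolinic acid system is suited, with an unhindered aryl bromide activated by its para formyl group.

Step 11
Reactants: 19 2,6-dimethoxy-4-(2,4,6-trimethoxyphenoxy)benzaldehyde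
Product: 21 2,6-dimethoxy-4-(2,4,6-trimethoxyphenoxy)phenol (A–B phenol), via aryl formate 20 (not isolated)
Conditions: mCPBA, CH2Cl2, 0 °C → rt; aq. NaHCO3 wash; then K2CO3 (cat.), MeOH, rt
Reagents that add atoms: meta-chloroperbenzoic acid, OOC(=O)c1cccc(Cl)c1
Why: Dakin-type Baeyer–Villiger oxidation in which the electron-rich di-ortho-methoxy aryl group migrates to oxygen to give the formate, which methanolysis cleaves to the phenol.

Step 12
Reactants: 22 5-bromo-1,2,3-trimethoxybenzene
Product: 23 6-bromo-2,3,4-trimethoxybenzaldehyde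
Conditions: Cl2CHOMe, TiCl4, CH2Cl2, 0 °C; then H2O
Reagents that add atoms: dichloromethyl methyl ether, COC(Cl)Cl; water, O
Why: Rieche formylation (Friedel–Crafts reaction with the chloro-oxocarbenium ion) at the only kind of free ring position, which is ortho and para to methoxy groups, so no regioisomer can form.

Step 13
Reactants: 21 2,6-dimethoxy-4-(2,4,6-trimethoxyphenoxy)phenol; 23 6-bromo-2,3,4-trimethoxybenzaldehyde
Product: 24 6-[2,6-dimethoxy-4-(2,4,6-trimethoxyphenoxy)phenoxy]-2,3,4-trimethoxybenzaldehyde (A–B–C aldehyde)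
Conditions: CuI (10 mol %), picolinic acid (20 mol %), K3PO4, DMSO, 100 °C, Ar
Reagents that add atoms: none
Why: Ullmann diaryl ether coupling in which the ortho formyl group activates the C–Br bond, allowing the hindered phenoxide to form the B–O–C ether with three ortho substituents.

Step 14
Reactants: 24 6-[2,6-dimethoxy-4-(2,4,6-trimethoxyphenoxy)phenoxy]-2,3,4-trimethoxybenzaldehyde
Product: 26 6-[2,6-dimethoxy-4-(2,4,6-trimethoxyphenoxy)phenoxy]-2,3,4-trimethoxyphenol (A–B–C phenol), via aryl formate 25 (not isolated)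
Conditions: mCPBA, CH2Cl2, 0 °C → rt; aq. NaHCO3 wash; then K2CO3 (cat.), MeOH, rt
Reagents that add atoms: meta-chloroperbenzoic acid, OOC(=O)c1cccc(Cl)c1
Why: Dakin-type Baeyer–Villiger oxidation with migration of the tetra-oxygenated aryl group, then methanolysis of the formate, unmasking the ring C hydroxyl that sits between OAr and OMe.

Step 15
Reactants: 26 6-[2,6-dimethoxy-4-(2,4,6-trimethoxyphenoxy)phenoxy]-2,3,4-trimethoxyphenol; 18 4-bromo-2,6-dimethoxybenzaldehyde
Product: 27 4-{6-[2,6-dimethoxy-4-(2,4,6-trimethoxyphenoxy)phenoxy]-2,3,4-trimethoxyphenoxy}-2,6-dimethoxybenzaldehyde (A–D aldehyde)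
Conditions: CuI (10 mol %), picolinic acid (20 mol %), K3PO4, DMSO, 90 °C, Ar
Reagents that add atoms: none
Why: Ullmann diaryl ether coupling of the flanked ring C phenoxide with the same unhindered, formyl-activated bromide as in step 10, now serving as ring D.

Step 16
Reactants: 27 4-{6-[2,6-dimethoxy-4-(2,4,6-trimethoxyphenoxy)phenoxy]-2,3,4-trimethoxyphenoxy}-2,6-dimethoxybenzaldehyde
Product: 29 4-{6-[2,6-dimethoxy-4-(2,4,6-trimethoxyphenoxy)phenoxy]-2,3,4-trimethoxyphenoxy}-2,6-dimethoxyphenol (A–D phenol, ArAD–OH), via aryl formate 28 (not isolated)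
Conditions: mCPBA, CH2Cl2, 0 °C → rt; aq. NaHCO3 wash; then K2CO3 (cat.), MeOH, rt
Reagents that add atoms: meta-chloroperbenzoic acid, OOC(=O)c1cccc(Cl)c1
Why: Dakin-type Baeyer–Villiger oxidation as in step 11, converting the formyl group of ring D into the hydroxyl flanked by two methoxy groups.

Step 17
Reactants: 29 A–D phenol (ArAD–OH); 3 3-chloro-4-methoxycyclobut-3-ene-1,2-dione
Product: 30 3-methoxy-4-(ArAD-oxy)cyclobut-3-ene-1,2-dione
Conditions: 3 (1.3 equiv), i-Pr2NEt (1.5 equiv), THF, −78 °C → rt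
Reagents that add atoms: none
Why: Addition–elimination (vinylogous acyl substitution) as in step 3, in which even the phenoxide flanked by two methoxy groups reacts because the electrophile is an unhindered acid-chloride-like carbon, so the D–O–E ether with four ortho substituents is made without aryl coupling.

Step 18
Reactants: 30 3-methoxy-4-(ArAD-oxy)cyclobut-3-ene-1,2-dione; 7 1-methoxyvinyllithium
Product: 32 3,4-dimethoxy-4-(1-methoxyethenyl)-2-(ArAD-oxy)cyclobut-2-en-1-one (racemic), via lithium alkoxide 31 (not isolated)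
Conditions: 7 (1.2 equiv) added to 30, THF, −78 °C; then MeOTf (1.5 equiv), −78 → 0 °C
Reagents that add atoms: methyl triflate, COS(=O)(=O)C(F)(F)F
Why: Organolithium 1,2-addition to the squarate carbonyl that is conjugated with the weaker aryloxy donor, followed by O-methylation of the alkoxide, as in step 5; here the di-ortho-methoxy aryloxy group also shields the other carbonyl, and the racemic quaternary carbon is erased in step 19.

Step 19
Reactants: 32 3,4-dimethoxy-4-(1-methoxyethenyl)-2-(ArAD-oxy)cyclobut-2-en-1-one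
Product: 35 3,4,5-trimethoxy-2-(ArAD-oxy)phenol (A–E phenol), via dienylketene 33 (not isolated), via cyclohexadienone 34 (not isolated)
Conditions: PhMe (degassed), 110 °C, Ar
Reagents that add atoms: none
Why: The same Moore–Liebeskind sequence as in step 6 (conrotatory ring opening with the methoxy group rotating outward, 6π electrocyclisation, enolisation) builds ring E with its five oxygens and leaves the hydroxyl next to the lone C–H free for ring F.

Step 20
Reactants: 35 3,4,5-trimethoxy-2-(ArAD-oxy)phenol (A–E phenol); 16 H–G–F bromide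
Product: 36 henicosa-O-methyl ether of the target, 2-(ArAD-oxy)-1-{3,4-dimethoxy-5-[3,4,5-trimethoxy-2-(3,4,5-trimethoxyphenoxy)phenoxy]phenoxy}-3,4,5-trimethoxybenzene
Conditions: CuI (20 mol %), picolinic acid (40 mol %), K3PO4, DMSO, 100 °C, Ar
Reagents that add atoms: none
Why: Ullmann diaryl ether coupling of the ring E phenoxide, which has only one ortho substituent, with the bromide of ring F, which has none, joining the two halves at the least hindered ether of the chain.

Step 21
Reactants: 36 henicosa-O-methyl ether of the target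
Product: 37 CNP0309601.0 (rings A–H joined as in 36, all 21 oxygen substituents as free OH)
Conditions: BBr3 (excess), CH2Cl2, −78 °C → rt, Ar; then H2O, 0 °C; Sephadex LH-20 under Ar
Reagents that add atoms: none
Why: Lewis-acid ether cleavage in which bromide attacks the methyl carbon of each boron-complexed aryl methyl ether, while the seven diaryl ether bonds are inert because both of their carbons are sp2; the product has no stereocentre.

**Compound list**

1 | squaric acid (3,4-dihydroxycyclobut-3-ene-1,2-dione) | O=C1C(O)=C(O)C1=O | starting material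
2 | squaryl dichloride (3,4-dichlorocyclobut-3-ene-1,2-dione) | O=C1C(Cl)=C(Cl)C1=O | intermediate
3 | 3-chloro-4-methoxycyclobut-3-ene-1,2-dione | COC1=C(Cl)C(=O)C1=O | intermediate
4 | 3,4,5-trimethoxyphenol | COc1cc(O)cc(OC)c1OC | starting material
5 | 3-methoxy-4-(3,4,5-trimethoxyphenoxy)cyclobut-3-ene-1,2-dione | COC1=C(Oc2cc(OC)c(OC)c(OC)c2)C(=O)C1=O | intermediate
6 | methyl vinyl ether | COC=C | starting material
7 | 1-methoxyvinyllithium | [Li]C(=C)OC | intermediate
8 | lithium 2-methoxy-1-(1-methoxyethenyl)-4-oxo-3-(3,4,5-trimethoxyphenoxy)cyclobut-2-en-1-olate (racemic) | [Li+].[O-]C1(C(=C)OC)C(OC)=C(Oc2cc(OC)c(OC)c(OC)c2)C1=O | intermediate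
9 | 3,4-dimethoxy-4-(1-methoxyethenyl)-2-(3,4,5-trimethoxyphenoxy)cyclobut-2-en-1-one (racemic) | O=C1C(Oc2cc(OC)c(OC)c(OC)c2)=C(OC)C1(OC)C(=C)OC | intermediate
10 | (3Z)-3,4,5-trimethoxy-2-(3,4,5-trimethoxyphenoxy)hexa-1,3,5-trien-1-one | O=C=C(Oc1cc(OC)c(OC)c(OC)c1)/C(OC)=C(OC)\C(=C)OC | intermediate
11 | 3,4,5-trimethoxy-2-(3,4,5-trimethoxyphenoxy)cyclohexa-2,4-dien-1-one | O=C1CC(OC)=C(OC)C(OC)=C1Oc1cc(OC)c(OC)c(OC)c1 | intermediate
12 | 3,4,5-trimethoxy-2-(3,4,5-trimethoxyphenoxy)phenol (H–G phenol) | Oc1cc(OC)c(OC)c(OC)c1Oc1cc(OC)c(OC)c(OC)c1 | intermediate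
13 | 4-bromo-2-methoxyphenol | COc1cc(Br)ccc1O | starting material
14 | 4-bromo-2-iodo-6-methoxyphenol | COc1cc(Br)cc(I)c1O | intermediate
15 | 5-bromo-1-iodo-2,3-dimethoxybenzene | COc1cc(Br)cc(I)c1OC | intermediate
16 | 5-bromo-2,3-dimethoxy-1-[3,4,5-trimethoxy-2-(3,4,5-trimethoxyphenoxy)phenoxy]benzene (H–G–F bromide) | COc1cc(Br)cc(Oc2cc(OC)c(OC)c(OC)c2Oc2cc(OC)c(OC)c(OC)c2)c1OC | intermediate
17 | 2,4,6-trimethoxyphenol | COc1cc(OC)c(O)c(OC)c1 | starting material
18 | 4-bromo-2,6-dimethoxybenzaldehyde | COc1cc(Br)cc(OC)c1C=O | starting material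
19 | 2,6-dimethoxy-4-(2,4,6-trimethoxyphenoxy)benzaldehyde | COc1cc(OC)c(Oc2cc(OC)c(C=O)c(OC)c2)c(OC)c1 | intermediate
20 | 2,6-dimethoxy-4-(2,4,6-trimethoxyphenoxy)phenyl formate | COc1cc(OC)c(Oc2cc(OC)c(OC=O)c(OC)c2)c(OC)c1 | intermediate
21 | 2,6-dimethoxy-4-(2,4,6-trimethoxyphenoxy)phenol | COc1cc(OC)c(Oc2cc(OC)c(O)c(OC)c2)c(OC)c1 | intermediate
22 | 5-bromo-1,2,3-trimethoxybenzene | COc1cc(Br)cc(OC)c1OC | starting material
23 | 6-bromo-2,3,4-trimethoxybenzaldehyde | COc1cc(Br)c(C=O)c(OC)c1OC | intermediate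
24 | 6-[2,6-dimethoxy-4-(2,4,6-trimethoxyphenoxy)phenoxy]-2,3,4-trimethoxybenzaldehyde | COc1cc(Oc2c(OC)cc(Oc3c(OC)cc(OC)cc3OC)cc2OC)c(C=O)c(OC)c1OC | intermediate
25 | 6-[2,6-dimethoxy-4-(2,4,6-trimethoxyphenoxy)phenoxy]-2,3,4-trimethoxyphenyl formate | COc1cc(Oc2c(OC)cc(Oc3c(OC)cc(OC)cc3OC)cc2OC)c(OC=O)c(OC)c1OC | intermediate
26 | 6-[2,6-dimethoxy-4-(2,4,6-trimethoxyphenoxy)phenoxy]-2,3,4-trimethoxyphenol | COc1cc(Oc2c(OC)cc(Oc3c(OC)cc(OC)cc3OC)cc2OC)c(O)c(OC)c1OC | intermediate
27 | 4-{6-[2,6-dimethoxy-4-(2,4,6-trimethoxyphenoxy)phenoxy]-2,3,4-trimethoxyphenoxy}-2,6-dimethoxybenzaldehyde | COc1cc(Oc2c(OC)cc(Oc3c(OC)cc(OC)cc3OC)cc2OC)c(Oc4cc(OC)c(C=O)c(OC)c4)c(OC)c1OC | intermediate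
28 | 4-{6-[2,6-dimethoxy-4-(2,4,6-trimethoxyphenoxy)phenoxy]-2,3,4-trimethoxyphenoxy}-2,6-dimethoxyphenyl formate | COc1cc(Oc2c(OC)cc(Oc3c(OC)cc(OC)cc3OC)cc2OC)c(Oc4cc(OC)c(OC=O)c(OC)c4)c(OC)c1OC | intermediate
29 | 4-{6-[2,6-dimethoxy-4-(2,4,6-trimethoxyphenoxy)phenoxy]-2,3,4-trimethoxyphenoxy}-2,6-dimethoxyphenol (ArAD–OH) | COc1cc(Oc2c(OC)cc(Oc3c(OC)cc(OC)cc3OC)cc2OC)c(Oc4cc(OC)c(O)c(OC)c4)c(OC)c1OC | intermediate
30 | 3-methoxy-4-(ArAD-oxy)cyclobut-3-ene-1,2-dione | COc1cc(Oc2c(OC)cc(Oc3c(OC)cc(OC)cc3OC)cc2OC)c(Oc4cc(OC)c(OC5=C(OC)C(=O)C5=O)c(OC)c4)c(OC)c1OC | intermediate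
31 | lithium 2-methoxy-1-(1-methoxyethenyl)-4-oxo-3-(ArAD-oxy)cyclobut-2-en-1-olate (racemic) | [Li+].COc1cc(Oc2c(OC)cc(Oc3c(OC)cc(OC)cc3OC)cc2OC)c(Oc4cc(OC)c(OC5=C(OC)C([O-])(C(=C)OC)C5=O)c(OC)c4)c(OC)c1OC | intermediate
32 | 3,4-dimethoxy-4-(1-methoxyethenyl)-2-(ArAD-oxy)cyclobut-2-en-1-one (racemic) | COc1cc(Oc2c(OC)cc(Oc3c(OC)cc(OC)cc3OC)cc2OC)c(Oc4cc(OC)c(OC5=C(OC)C(OC)(C(=C)OC)C5=O)c(OC)c4)c(OC)c1OC | intermediate
33 | (3Z)-3,4,5-trimethoxy-2-(ArAD-oxy)hexa-1,3,5-trien-1-one | COc1cc(Oc2c(OC)cc(Oc3c(OC)cc(OC)cc3OC)cc2OC)c(Oc4cc(OC)c(OC(=C=O)/C(OC)=C(OC)\C(=C)OC)c(OC)c4)c(OC)c1OC | intermediate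
34 | 3,4,5-trimethoxy-2-(ArAD-oxy)cyclohexa-2,4-dien-1-one | COc1cc(Oc2c(OC)cc(Oc3c(OC)cc(OC)cc3OC)cc2OC)c(Oc4cc(OC)c(OC5=C(OC)C(OC)=C(OC)CC5=O)c(OC)c4)c(OC)c1OC | intermediate
35 | 3,4,5-trimethoxy-2-(ArAD-oxy)phenol (A–E phenol) | COc1cc(Oc2c(OC)cc(Oc3c(OC)cc(OC)cc3OC)cc2OC)c(Oc4cc(OC)c(Oc5c(O)cc(OC)c(OC)c5OC)c(OC)c4)c(OC)c1OC | intermediate
36 | henicosa-O-methyl ether of the target, 2-(ArAD-oxy)-1-{3,4-dimethoxy-5-[3,4,5-trimethoxy-2-(3,4,5-trimethoxyphenoxy)phenoxy]phenoxy}-3,4,5-trimethoxybenzene | COc1cc(Oc2c(OC)cc(Oc3c(OC)cc(OC)cc3OC)cc2OC)c(Oc4cc(OC)c(Oc5c(Oc6cc(OC)c(OC)c(Oc7cc(OC)c(OC)c(OC)c7Oc7cc(OC)c(OC)c(OC)c7)c6)cc(OC)c(OC)c5OC)c(OC)c4)c(OC)c1OC | intermediate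
37 | CNP0309601.0 (octameric aryl ether A–H with 21 free hydroxyls) | Oc1cc(O)c(Oc2cc(O)c(Oc3cc(O)c(O)c(O)c3Oc3cc(O)c(Oc4c(Oc5cc(O)c(O)c(Oc6cc(O)c(O)c(O)c6Oc6cc(O)c(O)c(O)c6)c5)cc(O)c(O)c4O)c(O)c3)c(O)c2)c(O)c1 | target

**Count and risks**

Total step count: 21. Longest linear sequence: 11 steps (steps 10, 11, 13, 14, 15, 16, 17, 18, 19, 20, 21, from 17 and 18).

Step 5 – poor discrimination between the two squarate carbonyls in the organolithium addition, or displacement of the aryloxide instead of carbonyl addition; either would wrongly place the aryloxy group for the key step (step 18 carries the same risk but is helped by the bulk of its aryloxy group). Fallback, setting out from 2 (with 4 and 7) and coming back at 9: the regiochemistry would be fixed by symmetry. Compound 2 with two equivalents of 4 (i-Pr2NEt, THF, −78 °C → rt) should give the diaryl squarate 3,4-bis(3,4,5-trimethoxyphenoxy)cyclobut-3-ene-1,2-dione F1, whose two carbonyls are equivalent. Addition of 7 would give lithium 1-(1-methoxyethenyl)-4-oxo-2,3-bis(3,4,5-trimethoxyphenoxy)cyclobut-2-en-1-olate F2, methylated in the flask with MeOTf to 4-methoxy-4-(1-methoxyethenyl)-2,3-bis(3,4,5-trimethoxyphenoxy)cyclobut-2-en-1-one F3. In F3 only C-3 is the β-carbon of a vinylogous ester, so MeOH with i-Pr2NEt (cat.) at 0 °C should exchange that aryloxy group alone for methoxy by addition–elimination, releasing 4 and giving 9.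

Step 20 – slow insertion of copper into the electron-rich bromide of a large fragment, with catalyst decay, hydrodebromination and oxidation of the para-methoxyphenol 35 under hot basic conditions. Fallback, setting out from 16 and coming back at 36: the polarity of ring F would be inverted and the ether formed oxidatively at room temperature. Miyaura borylation of 16 (B2pin2, PdCl2(dppf), KOAc, dioxane, 90 °C) should give the pinacol boronate 2-{3,4-dimethoxy-5-[3,4,5-trimethoxy-2-(3,4,5-trimethoxyphenoxy)phenoxy]phenyl}-4,4,5,5-tetramethyl-1,3,2-dioxaborolane F4. Cleavage with NaIO4 and NH4OAc in acetone–water should give {3,4-dimethoxy-5-[3,4,5-trimethoxy-2-(3,4,5-trimethoxyphenoxy)phenoxy]phenyl}boronic acid F5. Chan–Lam coupling of F5 with 35 (Cu(OAc)2 20 mol %, pyridine, 4 Å molecular sieves, CH2Cl2, O2, rt) should then give 36.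

Step 21 – incomplete cleavage of some of the 21 methyl ethers, together with air oxidation of the pyrogallol-type rings while the free polyphenol is isolated. Fallback, setting out from 36 and coming back at 37: the crude product of the BBr3 reaction would not be isolated but acetylated at once (Ac2O, pyridine, DMAP cat., Ar) to the stable henicosaacetate of the target F6. F6 can be purified on silica and separated from under-cleaved congeners, which would be resubmitted to BBr3. Acid-catalysed methanolysis of F6 (HCl cat., degassed MeOH, 40 °C, Ar) and evaporation should then deliver 37 without exposing it to base.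

**Further compounds**

F1 | step 5 | 3,4-bis(3,4,5-trimethoxyphenoxy)cyclobut-3-ene-1,2-dione | O=C1C(Oc2cc(OC)c(OC)c(OC)c2)=C(Oc2cc(OC)c(OC)c(OC)c2)C1=O
F2 | step 5 | lithium 1-(1-methoxyethenyl)-4-oxo-2,3-bis(3,4,5-trimethoxyphenoxy)cyclobut-2-en-1-olate (racemic) | [Li+].[O-]C1(C(=C)OC)C(Oc2cc(OC)c(OC)c(OC)c2)=C(Oc2cc(OC)c(OC)c(OC)c2)C1=O
F3 | step 5 | 4-methoxy-4-(1-methoxyethenyl)-2,3-bis(3,4,5-trimethoxyphenoxy)cyclobut-2-en-1-one (racemic) | O=C1C(Oc2cc(OC)c(OC)c(OC)c2)=C(Oc2cc(OC)c(OC)c(OC)c2)C1(OC)C(=C)OC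
F4 | step 20 | 2-{3,4-dimethoxy-5-[3,4,5-trimethoxy-2-(3,4,5-trimethoxyphenoxy)phenoxy]phenyl}-4,4,5,5-tetramethyl-1,3,2-dioxaborolane | COc1cc(B2OC(C)(C)C(C)(C)O2)cc(Oc2cc(OC)c(OC)c(OC)c2Oc2cc(OC)c(OC)c(OC)c2)c1OC
F5 | step 20 | {3,4-dimethoxy-5-[3,4,5-trimethoxy-2-(3,4,5-trimethoxyphenoxy)phenoxy]phenyl}boronic acid | COc1cc(B(O)O)cc(Oc2cc(OC)c(OC)c(OC)c2Oc2cc(OC)c(OC)c(OC)c2)c1OC
F6 | step 21 | henicosaacetate of the target (all 21 hydroxyls as acetates) | CC(=O)Oc1cc(Oc2c(OC(C)=O)cc(Oc3c(OC(C)=O)cc(OC(C)=O)cc3OC(C)=O)cc2OC(C)=O)c(Oc4cc(OC(C)=O)c(Oc5c(Oc6cc(OC(C)=O)c(OC(C)=O)c(Oc7cc(OC(C)=O)c(OC(C)=O)c(OC(C)=O)c7Oc7cc(OC(C)=O)c(OC(C)=O)c(OC(C)=O)c7)c6)cc(OC(C)=O)c(OC(C)=O)c5OC(C)=O)c(OC(C)=O)c4)c(OC(C)=O)c1OC(C)=O
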